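**Retrosynth­etic overview**

1. The strategy rests on the fully substituted ring B: C1 CH2OAc, C2 OH, C3 lactone C=O, C4 lactol CH, C5 O‑aryl, C6 O‑acyl. Its C2 and C5 oxygens are para, and C5–C6–C1–C2 is a contiguous O,O,C,O‑bearing run that maps onto the four carbons of squaric acid; C3–C4 comes from an alkenyl unit carrying the lactol carbon as a diethyl acetal.
2. Disconnections, last to first: lactol (hydrolysis of an ethyl pseudo‑ester, then resolution), acetate, depsidone ester C6–O–C(=O) (lactonisation), diaryl ether C5–O–C2′ (SNAr of the ring B phenoxide on a ring A fluoride flanked by CHO and ester), C3–CO2 bond (directed lithiation/CO2), ring B (thermal ring expansion of a 4‑alkenylcyclobutenone).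
3. Ring order: cyclobutenone (squarate plus two organolithiums) → benzene ring B → phthalide pseudo‑ester → ring A (from 3,5‑difluorotoluene) joined through the diaryl ether → seven‑membered depsidone lactone → lactol unmasked last.

Key step: step 8

Assumption (chemistry): the lactol carbon equilibrates through the ring‑opened 2‑formylbenzoic acid form, so it is carried racemic and the (S) enantiomer is taken only in the last step, after which it must be kept cold in neutral aprotic media. Abbreviations: TMSE = 2‑(trimethylsilyl)ethyl, MOM = methoxymethyl, PMB = 4‑methoxybenzyl.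

**Route**

Step 1
Reactants: 1 squaric acid
Product: 2 squaryl dichloride (3,4‑dichlorocyclobut‑3‑ene‑1,2‑dione)
Conditions: SOCl2 (2.2 equiv), DMF (cat.), toluene, 80 °C
Reagents that add atoms: thionyl chloride, O=S(Cl)Cl
Why: DMF‑catalysed acid chloride formation should convert both vinylogous acid hydroxyls into chlorides.

Step 2
Reactants: 2 squaryl dichloride
Product: 3 bis[2‑(trimethylsilyl)ethyl] squarate
Conditions: Me3SiCH2CH2OH (2.1 equiv), 2,6‑lutidine, Et2O, 0 °C → rt
Reagents that add atoms: 2‑(trimethylsilyl)ethanol, C[Si](C)(C)CCO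
Why: Addition–elimination of the alcohol at the vinylogous acid chloride carbons (acylation‑type substitution) should give the diester, the hindered base taking up HCl without attacking the squarate.

Step 3
Reactants: 4 3,3‑diethoxyprop‑1‑yne
Product: 5 (E)‑tributyl(3,3‑diethoxyprop‑1‑en‑1‑yl)stannane
Conditions: Bu3SnH (1.1 equiv), AIBN (cat.), neat, 85 °C; distillation
Reagents that add atoms: tributyltin hydride, CCCC[SnH](CCCC)CCCC
Why: Radical hydrostannylation of the terminal alkyne places tin at the terminus, and reversible stannyl radical addition at this temperature should equilibrate the adduct to the E isomer.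

Step 4
Reactants: 5 (E)‑tributyl(3,3‑diethoxyprop‑1‑en‑1‑yl)stannane, 3 bis[2‑(trimethylsilyl)ethyl] squarate
Product: 7 rac‑4‑[(E)‑3,3‑diethoxyprop‑1‑enyl]‑4‑hydroxy‑2,3‑bis[2‑(trimethylsilyl)ethoxy]cyclobut‑2‑en‑1‑one, via (E)‑3,3‑diethoxyprop‑1‑enyllithium 6 (not isolated)
Conditions: 5, n‑BuLi, THF, −78 °C; then 3, THF, −78 °C; aq. NH4Cl, −78 °C
Reagents that add atoms: none
Why: Tin–lithium exchange with retention of alkene geometry followed by 1,2‑addition to one of the two equivalent squarate carbonyls should give the tertiary carbinol, whose quaternary stereocentre forms racemic and is later destroyed.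

Step 5
Reactants: 7 the 4‑hydroxycyclobutenone
Product: 8 rac‑4‑[(E)‑3,3‑diethoxyprop‑1‑enyl]‑4‑(methoxymethoxy)‑2,3‑bis[2‑(trimethylsilyl)ethoxy]cyclobut‑2‑en‑1‑one
Conditions: MOMCl, i‑Pr2NEt, CH2Cl2, 0 °C → rt
Reagents that add atoms: chloromethyl methyl ether, COCCl
Why: O‑alkylation of the tertiary alcohol with the reactive α‑chloro ether under amine base (acetal‑type protection) should cap the oxygen that becomes the C2 phenol.

Step 6
Reactants: 9 (tributylstannyl)methanol
Product: 10 tributyl[(4‑methoxybenzyloxy)methyl]stannane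
Conditions: NaH, PMBCl, Bu4NI (cat.), THF/DMF, 0 °C → rt
Reagents that add atoms: 4‑methoxybenzyl chloride, COc1ccc(CCl)cc1
Why: Williamson ether synthesis on the primary alkoxide should give the PMB ether without touching the C–Sn bond.

Step 7
Reactants: 10 tributyl[(4‑methoxybenzyloxy)methyl]stannane, 8 the 4‑OMOM cyclobutenone
Product: 13 rac‑4‑[(E)‑3,3‑diethoxyprop‑1‑enyl]‑4‑(methoxymethoxy)‑3‑[(4‑methoxybenzyloxy)methyl]‑2‑[2‑(trimethylsilyl)ethoxy]cyclobut‑2‑en‑1‑one, via [(4‑methoxybenzyloxy)methyl]lithium 11 (not isolated), via lithium cyclobutenolate adduct 12 (not isolated)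
Conditions: 10, n‑BuLi, THF, −78 °C; 8, −78 °C; (CF3CO)2O (1.3 equiv), −78 °C, 20 min; aq. NaHCO3, −78 °C → rt
Reagents that add atoms: water, O
Why: The α‑alkoxymethyllithium from tin–lithium exchange adds 1,2 to the only remaining carbonyl, and trifluoroacetylation of the alkoxide triggers ionisation to an alkoxy‑stabilised cyclobutenyl cation that is hydrolysed at the distal OTMSE carbon (1,3‑carbonyl transposition of squarate adducts), the uncontrolled carbinol stereocentre of 12 being lost in the process.

Step 8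
Reactants: 13 the transposed cyclobutenone
Product: 16 2‑(diethoxymethyl)‑4‑(methoxymethoxy)‑5‑[(4‑methoxybenzyloxy)methyl]‑6‑[2‑(trimethylsilyl)ethoxy]phenol, via dienylketene 14 (not isolated), via cyclohexa‑2,4‑dienone 15 (not isolated)
Conditions: degassed toluene (0.02 M), 110 °C, argon
Reagents that add atoms: none
Why: Heating should open the cyclobutenone by conrotatory 4π electrocyclic cleavage of the C(=O)–C(sp3) bond to dienylketene 14, after which 6π electrocyclisation joins the ketene carbon (future C5) to the alkene terminus (future C4) and enolisation of dienone 15 gives phenol 16 irreversibly. The closest known reaction type is the thermal ring expansion of squarate‑derived 4‑alkenyl‑4‑alkoxycyclobutenones to hydroquinone monoethers. Benzene ring B is closed by this disrotatory 6π electrocyclisation onto the E‑alkene terminus, whose inward substituent is hydrogen, and no other ring forms. No stereocentre is created: the racemic quaternary carbon of 13 becomes aromatic C2 and the transient sp3 carbon of 15 is lost on tautomerisation. The selectivity needed is regiochemical (C5–OH free, C2–O protected, CH2OPMB at C1, OTMSE at C6) and is fixed beforehand by the order of the two organolithium additions and the carbonyl transposition, while outward rotation of the OMOM donor in the ring opening places the alkenyl group cis to the ketene. Acetal, MOM, PMB and TMSE groups should all tolerate neutral thermolysis.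

Step 9
Reactants: 16 the ring B phenol
Product: 19 rac‑3‑ethoxy‑4‑hydroxy‑7‑(methoxymethoxy)‑6‑[(4‑methoxybenzyloxy)methyl]‑5‑[2‑(trimethylsilyl)ethoxy]isobenzofuran‑1(3H)‑one, via C3‑lithiated lithium phenoxide 17 (not isolated), via 2‑(diethoxymethyl)benzoic acid 18 (not isolated)
Conditions: n‑BuLi (1.05 equiv), THF, −78 °C; s‑BuLi (2 equiv), TMEDA, −78 °C; CO2 (g), −78 → 0 °C; cold 1 M HCl to pH 4; PPTS (cat.), CH2Cl2, rt
Reagents that add atoms: carbon dioxide, O=C=O
Why: Directed ortho‑metalation should remove the only ring B hydrogen, which lies between the cooperating OMOM and acetal directing groups, and after carboxylation the acid closes on the neighbouring acetal with loss of ethanol to give the pseudo‑ester, whose acetal carbon forms racemic.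

Step 10
Reactants: 20 3,5‑difluorotoluene
Product: 22 2,6‑difluoro‑4‑methylbenzaldehyde, via 2,6‑difluoro‑4‑methylphenyllithium 21 (not isolated)
Conditions: n‑BuLi, THF, −78 °C; DMF, −78 → 0 °C; aq. HCl
Reagents that add atoms: N,N‑dimethylformamide, CN(C)C=O
Why: Ortho‑lithiation at the most acidic position between the two fluorines followed by formylation with DMF should give the symmetrical aldehyde.

Step 11
Reactants: 22 2,6‑difluoro‑4‑methylbenzaldehyde
Product: 25 2,4‑difluoro‑3‑formyl‑6‑methylbenzoic acid, via lithium α‑amino alkoxide 23 (not isolated), via ring‑lithiated amino alkoxide 24 (not isolated)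
Conditions: lithium 4‑methylpiperazin‑1‑ide (from 1‑methylpiperazine, n‑BuLi), THF, −78 °C; s‑BuLi (1.2 equiv), −78 °C; CO2 (g), −78 °C; 2 M HCl, rt
Reagents that add atoms: carbon dioxide, O=C=O
Why: The aldehyde is masked in situ as its lithium α‑amino alkoxide, fluorine‑directed ortho‑lithiation then occurs at either of the two symmetry‑equivalent ring positions (kept cold to prevent aryne formation), and carboxylation followed by acid work‑up returns the aldehyde.

Step 12
Reactants: 25 2,4‑difluoro‑3‑formyl‑6‑methylbenzoic acid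
Product: 26 2‑(trimethylsilyl)ethyl 2,4‑difluoro‑3‑formyl‑6‑methylbenzoate
Conditions: Me3SiCH2CH2OH, PPh3, DIAD, THF, 0 °C → rt
Reagents that add atoms: 2‑(trimethylsilyl)ethanol, C[Si](C)(C)CCO
Why: Mitsunobu esterification alkylates the carboxylate oxygen, so the di‑ortho‑substituted acid is esterified without attack at its hindered carbonyl and without amine nucleophiles that could displace fluoride.

Step 13
Reactants: 26 the difluoro TMSE ester
Product: 27 2‑(trimethylsilyl)ethyl 4‑tert‑butoxy‑2‑fluoro‑3‑formyl‑6‑methylbenzoate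
Conditions: KOt‑Bu (1.0 equiv), THF, −78 → −40 °C
Reagents that add atoms: potassium tert‑butoxide, CC(C)(C)[O-].[K+]
Why: SNAr by the bulky alkoxide should occur at the fluorine para to the ester and ortho to CHO, which has a hydrogen neighbour, rather than at the fluorine wedged between ester and CHO, and the new donor deactivates the product towards a second substitution.

Step 14
Reactants: 19 the phthalide phenol, 27 the ring A fluoride
Product: 28 2‑(trimethylsilyl)ethyl 4‑tert‑butoxy‑3‑formyl‑6‑methyl‑2‑{[3‑ethoxy‑7‑(methoxymethoxy)‑6‑[(4‑methoxybenzyloxy)methyl]‑1‑oxo‑5‑[2‑(trimethylsilyl)ethoxy]‑1,3‑dihydroisobenzofuran‑4‑yl]oxy}benzoate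
Conditions: K2CO3, DMF, 4 Å molecular sieves, 50 °C
Reagents that add atoms: none
Why: SNAr of the only free phenoxide (C5–O) on the remaining fluoride, activated by ortho formyl and ortho ester groups, should give the tetra‑ortho‑substituted diaryl ether, the sparingly soluble KF limiting premature TMSE ester cleavage.

Step 15
Reactants: 28 the diaryl ether
Product: 29 4‑tert‑butoxy‑2‑{[3‑ethoxy‑5‑hydroxy‑7‑(methoxymethoxy)‑6‑[(4‑methoxybenzyloxy)methyl]‑1‑oxo‑1,3‑dihydroisobenzofuran‑4‑yl]oxy}‑3‑formyl‑6‑methylbenzoic acid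
Conditions: TASF (tris(dimethylamino)sulfonium difluorotrimethylsilicate, 4 equiv), DMF, 0 → 40 °C; cold 0.1 M HCl
Reagents that add atoms: none
Why: Fluoride attack at silicon with β‑elimination of ethene (Peterson‑type fragmentation) should release first the ring A carboxylate and then the C6 phenoxide under anhydrous conditions that spare the pseudo‑ester, the carboxylate deactivating ring A towards Smiles‑type aryl migration.

Step 16
Reactants: 29 the hydroxy acid
Product: 30 protected rac‑depsidone (galbinic acid skeleton with C1 CH2OPMB, C2 OMOM, ring A O‑tert‑butyl ether and the lactol as its O‑ethyl pseudo‑ester)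
Conditions: DCC, DMAP (cat.), CH2Cl2 (0.01 M), rt
Reagents that add atoms: none
Why: Carbodiimide activation of the acid and intramolecular acylation of the adjacent C6 phenol (Steglich‑type lactonisation) should close the seven‑membered depsidone ring, which the diaryl ether preorganises.

Step 17
Reactants: 30 the protected depsidone
Product: 31 the C1 benzylic alcohol (PMB removed; MOM, tert‑butyl and ethyl pseudo‑ester retained)
Conditions: DDQ, CH2Cl2/pH 7 buffer (18:1), 0 °C → rt; used at once
Reagents that add atoms: none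
Why: Oxidative PMB ether cleavage by DDQ is selective for the electron‑rich anisyl ring and, being neutral, should not induce migration of the depsidone acyl group to the liberated primary alcohol.

Step 18
Reactants: 31 the benzylic alcohol
Product: 32 the C1 acetoxymethyl depsidone (MOM, tert‑butyl and ethyl pseudo‑ester retained)
Conditions: Ac2O, pyridine, DMAP (cat.), CH2Cl2, 0 °C
Reagents that add atoms: acetic anhydride, CC(=O)OC(C)=O
Why: Acylation of the only free hydroxyl, a primary alcohol, should be fast and outrun translactonisation.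

Step 19
Reactants: 32 the protected acetate
Product: 33 rac‑galbinic acid
Conditions: TFA/H2O (9:1), 0 °C → rt
Reagents that add atoms: water, O
Why: Aqueous acidolysis should cleave the MOM acetal and the aryl tert‑butyl ether and hydrolyse the ethyl pseudo‑ester through its acyloxocarbenium ion while sparing the primary acetate and the aryl ester, the lactol carbon forming racemic.

Step 20
Reactants: 33 rac‑galbinic acid
Product: 34 galbinic acid, (S) at the lactol carbon
Conditions: preparative HPLC on immobilised amylose tris(3,5‑dimethylphenylcarbamate), n‑heptane/EtOAc, 5 °C; cold evaporation; (R) fraction re‑equilibrated (MeCN/H2O, cat. AcOH, rt) and recycled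
Reagents that add atoms: none
Why: Resolution on a chiral stationary phase should separate the lactol enantiomers under cold, neutral, aprotic conditions where ring–chain tautomerism is slow, so the stereocentre is fixed by selection rather than by a reaction and the antipode is not lost.

**Compound list**

1 | squaric acid | OC1=C(O)C(=O)C1=O | starting material
2 | squaryl dichloride | ClC1=C(Cl)C(=O)C1=O | intermediate
3 | bis[2‑(trimethylsilyl)ethyl] squarate | C[Si](C)(C)CCOC1=C(OCC[Si](C)(C)C)C(=O)C1=O | intermediate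
4 | 3,3‑diethoxyprop‑1‑yne | C#CC(OCC)OCC | starting material
5 | (E)‑tributyl(3,3‑diethoxyprop‑1‑en‑1‑yl)stannane | CCCC[Sn](CCCC)(CCCC)/C=C/C(OCC)OCC | intermediate
6 | (E)‑3,3‑diethoxyprop‑1‑enyllithium (not isolated) | [Li]/C=C/C(OCC)OCC | intermediate
7 | rac‑4‑[(E)‑3,3‑diethoxyprop‑1‑enyl]‑4‑hydroxy‑2,3‑bis(TMSE‑oxy)cyclobut‑2‑en‑1‑one | O=C1C(OCC[Si](C)(C)C)=C(OCC[Si](C)(C)C)C1(O)/C=C/C(OCC)OCC | intermediate
8 | rac‑4‑[(E)‑3,3‑diethoxyprop‑1‑enyl]‑4‑(methoxymethoxy)‑2,3‑bis(TMSE‑oxy)cyclobut‑2‑en‑1‑one | O=C1C(OCC[Si](C)(C)C)=C(OCC[Si](C)(C)C)C1(OCOC)/C=C/C(OCC)OCC | intermediate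
9 | (tributylstannyl)methanol | OC[Sn](CCCC)(CCCC)CCCC | starting material
10 | tributyl[(4‑methoxybenzyloxy)methyl]stannane | COc1ccc(COC[Sn](CCCC)(CCCC)CCCC)cc1 | intermediate
11 | [(4‑methoxybenzyloxy)methyl]lithium (not isolated) | [Li]COCc1ccc(OC)cc1 | intermediate
12 | lithium alkoxide of the 1,2‑adduct of 11 to 8 (not isolated, diastereomer mixture) | [Li]OC1(COCc2ccc(OC)cc2)C(OCC[Si](C)(C)C)=C(OCC[Si](C)(C)C)C1(OCOC)/C=C/C(OCC)OCC | intermediate
13 | rac‑4‑[(E)‑3,3‑diethoxyprop‑1‑enyl]‑4‑(methoxymethoxy)‑3‑[(4‑methoxybenzyloxy)methyl]‑2‑(TMSE‑oxy)cyclobut‑2‑en‑1‑one | O=C1C(OCC[Si](C)(C)C)=C(COCc2ccc(OC)cc2)C1(OCOC)/C=C/C(OCC)OCC | intermediate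
14 | dienylketene from ring opening of 13 (not isolated) | O=C=C(OCC[Si](C)(C)C)/C(COCc1ccc(OC)cc1)=C(/OCOC)\C=C\C(OCC)OCC | intermediate
15 | rac‑6‑(diethoxymethyl)‑4‑(methoxymethoxy)‑3‑[(4‑methoxybenzyloxy)methyl]‑2‑(TMSE‑oxy)cyclohexa‑2,4‑dien‑1‑one (not isolated) | O=C1C(OCC[Si](C)(C)C)=C(COCc2ccc(OC)cc2)C(OCOC)=CC1C(OCC)OCC | intermediate
16 | 2‑(diethoxymethyl)‑4‑(methoxymethoxy)‑5‑[(4‑methoxybenzyloxy)methyl]‑6‑(TMSE‑oxy)phenol | COc1ccc(COCc2c(OCOC)cc(C(OCC)OCC)c(O)c2OCC[Si](C)(C)C)cc1 | intermediate
17 | C3‑lithiated lithium phenoxide of 16 (not isolated) | COc1ccc(COCc2c(OCOC)c([Li])c(C(OCC)OCC)c(O[Li])c2OCC[Si](C)(C)C)cc1 | intermediate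
18 | 2‑(diethoxymethyl)‑3‑hydroxy‑6‑(methoxymethoxy)‑5‑[(4‑methoxybenzyloxy)methyl]‑4‑(TMSE‑oxy)benzoic acid (not isolated) | COc1ccc(COCc2c(OCOC)c(C(=O)O)c(C(OCC)OCC)c(O)c2OCC[Si](C)(C)C)cc1 | intermediate
19 | rac‑3‑ethoxy‑4‑hydroxy‑7‑(methoxymethoxy)‑6‑[(4‑methoxybenzyloxy)methyl]‑5‑(TMSE‑oxy)isobenzofuran‑1(3H)‑one | COc1ccc(COCc2c(OCOC)c3C(=O)OC(OCC)c3c(O)c2OCC[Si](C)(C)C)cc1 | intermediate
20 | 3,5‑difluorotoluene | Cc1cc(F)cc(F)c1 | starting material
21 | 2,6‑difluoro‑4‑methylphenyllithium (not isolated) | [Li]c1c(F)cc(C)cc1F | intermediate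
22 | 2,6‑difluoro‑4‑methylbenzaldehyde | Cc1cc(F)c(C=O)c(F)c1 | intermediate
23 | lithium α‑(4‑methylpiperazin‑1‑yl) alkoxide of 22 (not isolated) | [Li]OC(c1c(F)cc(C)cc1F)N1CCN(C)CC1 | intermediate
24 | 3‑lithio derivative of 23 (not isolated) | [Li]OC(c1c(F)cc(C)c([Li])c1F)N1CCN(C)CC1 | intermediate
25 | 2,4‑difluoro‑3‑formyl‑6‑methylbenzoic acid | Cc1cc(F)c(C=O)c(F)c1C(=O)O | intermediate
26 | 2‑(trimethylsilyl)ethyl 2,4‑difluoro‑3‑formyl‑6‑methylbenzoate | C[Si](C)(C)CCOC(=O)c1c(C)cc(F)c(C=O)c1F | intermediate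
27 | 2‑(trimethylsilyl)ethyl 4‑tert‑butoxy‑2‑fluoro‑3‑formyl‑6‑methylbenzoate | C[Si](C)(C)CCOC(=O)c1c(C)cc(OC(C)(C)C)c(C=O)c1F | intermediate
28 | tetra‑ortho‑substituted diaryl ether (ring B C5–O–C2′ ring A; both TMSE groups present) | COc1ccc(COCc2c(OCOC)c3C(=O)OC(OCC)c3c(Oc3c(C=O)c(OC(C)(C)C)cc(C)c3C(=O)OCC[Si](C)(C)C)c2OCC[Si](C)(C)C)cc1 | intermediate
29 | diaryl ether hydroxy acid (free C6 phenol, free ring A acid) | COc1ccc(COCc2c(OCOC)c3C(=O)OC(OCC)c3c(Oc3c(C=O)c(OC(C)(C)C)cc(C)c3C(=O)O)c2O)cc1 | intermediate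
30 | protected rac‑depsidone (PMB ether, MOM ether, tert‑butyl ether, ethyl pseudo‑ester) | COc1ccc(COCc2c(OCOC)c3c(c4c2OC(=O)c2c(C)cc(OC(C)(C)C)c(C=O)c2O4)C(OCC)OC3=O)cc1 | intermediate
31 | C1 hydroxymethyl depsidone (MOM, tert‑butyl, ethyl pseudo‑ester) | OCc1c(OCOC)c2c(c3c1OC(=O)c1c(C)cc(OC(C)(C)C)c(C=O)c1O3)C(OCC)OC2=O | intermediate
32 | C1 acetoxymethyl depsidone (MOM, tert‑butyl, ethyl pseudo‑ester) | CC(=O)OCc1c(OCOC)c2c(c3c1OC(=O)c1c(C)cc(OC(C)(C)C)c(C=O)c1O3)C(OCC)OC2=O | intermediate
33 | rac‑galbinic acid | CC(=O)OCc1c(O)c2c(c3c1OC(=O)c1c(C)cc(O)c(C=O)c1O3)C(O)OC2=O | intermediate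
34 | galbinic acid, (S) at the lactol carbon | CC(=O)OCc1c(O)c2c(c3c1OC(=O)c1c(C)cc(O)c(C=O)c1O3)[C@@H](O)OC2=O | target

**Totals**

Total step count: 20. Longest linear sequence: 14 steps (steps 1, 2, 4, 5, 7, 8, 9 and 14–20, from squaric acid).

**Steps most likely to fail, with fallbacks**

Step 9. Ring lithiation of the electron‑rich phenoxide may be slow, and the base may instead deprotonate the two benzylic ether CH2 groups, leading to Wittig rearrangement. The fallback replaces deprotonation by halogen–lithium exchange. It sets out from 16, which is silylated (TBSCl, imidazole, DMF) to the tert‑butyldimethylsilyl ether of 16 F1. Bromination with NBS in MeCN at 0 °C at the only free ring B position (ortho to OMOM, para to OTMSE) should give the C3 bromide F2. Exchange with t‑BuLi (2.1 equiv) in THF at −100 °C, which is far faster than any deprotonation, and CO2 quench should give the silyl‑protected 2‑(diethoxymethyl)benzoic acid F3, which closes with PPTS to the silyl‑protected ethoxyphthalide F4. Bu4NF buffered with AcOH in THF at 0 °C should remove the aryl silyl ether much faster than the aryl TMSE ether, and the route is rejoined at 19.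

Step 14. Attack at the doubly flanked fluoride may be slow, and the fluoride released may cleave the TMSE ester early, turning the electrophile into an unreactive carboxylate. The fallback separates the two deprotections so that the SNAr can be forced. It sets out from acid 25 and phenol 19. Mitsunobu esterification of 25 with allyl alcohol should give allyl 2,4‑difluoro‑3‑formyl‑6‑methylbenzoate F5, and KOt‑Bu as in step 13 should give allyl 4‑tert‑butoxy‑2‑fluoro‑3‑formyl‑6‑methylbenzoate F6. Coupling of F6 with 19 (Cs2CO3, DMSO, 80–100 °C) should give the allyl ester diaryl ether F7, whose ester is indifferent to fluoride. Pd(PPh3)4 with morpholine should then give the diaryl ether acid still carrying the C6 TMSE ether F8, and TASF in DMF removes that ether, rejoining the route at 29.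

Step 20. The lactol may racemise on the column or during evaporation, so that the enantiomers cannot be collected pure. The fallback separates covalent diastereomers that are cleaved without touching the lactol C–O bond. It sets out from 33, which with 1‑chloro‑N,N,2‑trimethylprop‑1‑en‑1‑amine in CH2Cl2 at 0 °C should give the 3‑chlorophthalide F9. Koenigs–Knorr‑type reaction of F9 with (S)‑1‑(4‑methoxyphenyl)ethanol and Ag2CO3 should give two configurationally stable pseudo‑esters, separable on silica or by crystallisation: the (S)‑lactol (S)‑1‑(4‑methoxyphenyl)ethyl pseudo‑ester F10 and the (R)‑lactol diastereomer F11. DDQ in CH2Cl2/pH 7 buffer at 0 °C should oxidise the auxiliary's benzylic C–H of F10 and release the lactol with retention, rejoining the route at 34. F11 is cleaved in the same way and its lactol re‑equilibrated to 33 for recycling.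

**Further compounds**

F1 | step 9 | tert‑butyldimethylsilyl ether of phenol 16 | COc1ccc(COCc2c(OCOC)cc(C(OCC)OCC)c(O[Si](C)(C)C(C)(C)C)c2OCC[Si](C)(C)C)cc1
F2 | step 9 | C3 bromide of F1 | COc1ccc(COCc2c(OCOC)c(Br)c(C(OCC)OCC)c(O[Si](C)(C)C(C)(C)C)c2OCC[Si](C)(C)C)cc1
F3 | step 9 | silyl‑protected 2‑(diethoxymethyl)benzoic acid | COc1ccc(COCc2c(OCOC)c(C(=O)O)c(C(OCC)OCC)c(O[Si](C)(C)C(C)(C)C)c2OCC[Si](C)(C)C)cc1
F4 | step 9 | rac‑4‑(tert‑butyldimethylsilyloxy) analogue of ethoxyphthalide 19 | COc1ccc(COCc2c(OCOC)c3C(=O)OC(OCC)c3c(O[Si](C)(C)C(C)(C)C)c2OCC[Si](C)(C)C)cc1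
F5 | step 14 | allyl 2,4‑difluoro‑3‑formyl‑6‑methylbenzoate | C=CCOC(=O)c1c(C)cc(F)c(C=O)c1F
F6 | step 14 | allyl 4‑tert‑butoxy‑2‑fluoro‑3‑formyl‑6‑methylbenzoate | C=CCOC(=O)c1c(C)cc(OC(C)(C)C)c(C=O)c1F
F7 | step 14 | allyl ester analogue of diaryl ether 28 | COc1ccc(COCc2c(OCOC)c3C(=O)OC(OCC)c3c(Oc3c(C=O)c(OC(C)(C)C)cc(C)c3C(=O)OCC=C)c2OCC[Si](C)(C)C)cc1
F8 | step 14 | diaryl ether acid with the C6 TMSE ether retained | COc1ccc(COCc2c(OCOC)c3C(=O)OC(OCC)c3c(Oc3c(C=O)c(OC(C)(C)C)cc(C)c3C(=O)O)c2OCC[Si](C)(C)C)cc1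
F9 | step 20 | rac‑3‑chlorophthalide from galbinic acid (lactol OH replaced by Cl) | CC(=O)OCc1c(O)c2c(c3c1OC(=O)c1c(C)cc(O)c(C=O)c1O3)C(Cl)OC2=O
F10 | step 20 | (S)‑lactol O‑[(S)‑1‑(4‑methoxyphenyl)ethyl] pseudo‑ester of galbinic acid | CC(=O)OCc1c(O)c2c(c3c1OC(=O)c1c(C)cc(O)c(C=O)c1O3)[C@@H](O[C@@H](C)c1ccc(OC)cc1)OC2=O
F11 | step 20 | (R)‑lactol O‑[(S)‑1‑(4‑methoxyphenyl)ethyl] pseudo‑ester of galbinic acid | CC(=O)OCc1c(O)c2c(c3c1OC(=O)c1c(C)cc(O)c(C=O)c1O3)[C@H](O[C@@H](C)c1ccc(OC)cc1)OC2=O
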